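- In the north-west run, product reached 58.9% of the electrophile charged by 2.00 min and then crept to 65.8% by 8.00 min, while the electrophile, charged in less than the nucleophile and so the limiting reagent on paper, still stood at 35.2%.

all flasks: electrophile 0.084 M; nucleophile 0.0924 M

| flask | free base | remark | time |
|---|---|---|---|
| north-west | 0.015 M | run made earlier |  |
| midnight | 0.0250 M |  | 8.0 min |
| noon | 0.0330 M |  | 8.0 min |
| dusk | 0.0430 M |  | 8.0 min |

- north-west (time / min: electrophile / %, product / %): 0.667: 54.3, 44.9; 1.00: 48.4, 53.4; 2.00: 38.0, 58.9; 3.00: 37.6, 62.9; 5.00: 35.6, 64.0; 8.00: 35.2, 65.8

(scatter of a reading: 1 percentage point)

- the numbers in the tables scatter by 1 percentage point (one standard deviation)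
- reactions considered so far: electrophile + nucleophile -> acid set free + product; nucleophile + acid set free <-> protonated nucleophile; acid set free + free base <-> salt of the base
- no earlier run changes the charge of free base; that part of a forecast is a guess

* part of the electrophile that has reacted at the end, midnight
* part of the electrophile that has reacted at the end, noon
* part of the electrophile that has reacted at the end, dusk
* what raising the concentration of free base from its lowest to its highest value here does to the part of the electrophile that has reacted (changes below 5 percentage points count as none) (no change / it rises / it falls)

- Our balance is this: each electrophile reacted takes one nucleophile and sets free one acid, the free base takes up acid, and further acid ties a second nucleophile as protonated nucleophile.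
- For noon that gives 74.6%, our stall share: the nucleophile and free base charges, each as a fraction of the electrophile charge, added and divided by two.
- Against north-west's product reading above, with its scatter of 1 percentage point, the same balance gives 63.9%.
- Even in dusk, nucleophile and free base together come to less than two per electrophile, so we expect electrophile to remain in each flask.
- At 8.0 min we expect midnight near 69.9%, noon near 74.6% and dusk near 80.6%, with the free base held as salt of the base and the nucleophile in product and protonated nucleophile.
- Leave the nucleophile and free base charges as weighed: the stall share moves with both, rising 11 points from midnight to dusk, more than the 5 points that counts, though no earlier run changed the free base, so that part is a guess.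
- The forecast gives 70.5%, 75.3% and 81%, a little above ours at midnight, and says it rises, holding that “the base seems to work fully, though this is inferred from one charge”.
- The flasks gave 70.9%, 75.2% and 80.5%; for the reacted part from midnight to dusk, it rises, by 9.6 points.

    electrophile + nucleophile → acid set free + product (k = 0.290 M⁻¹ s⁻¹)
    nucleophile + acid set free ⇌ protonated nucleophile, settled at all times (K = 30000 M⁻¹)
    acid set free + free base ⇌ salt of the base, settled at all times (K = 2.60 × 10⁵ M⁻¹)

- In noon, the half-life of the electrophile by its reaction with the nucleophile was 0.79 min at 0.398 min, short against the 8.0 min of the run, but 69 min at 8.00 min, long against it. At that time noon held 0.63% of its nucleophile charge unbound and stood at 75.2%, beside its stall share of 74.6%. The same flask as noon with the nucleophile cut to 44.0% of the electrophile charge has a stall share of 41.7%, and it gave 41.7% at 8.00 min.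

The runs stem from a simulated flask with constants of no real substance, noise included.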